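**Plan**
1. Retrosynthesis first cuts the fourteen O–CH3 bonds (all hydroxyls but one are carried as methyl ethers), then opens ring C at C-2–C-3, C-1–C-6 and C-3–C-4, which splits the hexamer into an A–B half and a D–E–F half.
2. Enabling feature: ring C has five oxygens and one C–H (C-2), with the ether to ring B at C-1 and the ether to ring D at C-6. It is therefore a two-carbon aryloxyalkyne unit (C-1, C-2) joined to a four-carbon, fully oxygenated vinylketene unit (C-3 to C-6), and both crowded ethers can be made before ring C exists.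
3. Forward: the A–O–B, F–O–E and E–O–D ethers come from copper-catalysed coupling of phenols with bromodimethoxybenzaldehydes, each followed by Dakin oxidation to the next phenol.
4. The A–B phenol becomes an aryl ethynyl ether via trichloroethylene. The D–E–F phenol is attached to squaric acid dichloride (exchange on dimethyl squarate would be uphill), and reduction and methylation give the cyclobutenone.
5. Ring C is the only ring built and is formed last but one, by thermal vinylketene/ynol ether benzannulation; BBr3 then frees all fifteen hydroxyls.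
6. Stereochemistry: the target has no stereocentre; the sp3 centres of the cyclobutenone and of the cascade intermediates are racemic and disappear on aromatisation.

Key step: step 13

Remarks
- Ring letters: A = terminal 2,4,6-trioxygenated ring, B, C = central pentaoxygenated ring, D, E, F = terminal 3,4,5-trioxygenated ring. Ring C: C-1 (O to ring B), C-2 (H), C-3, C-4, C-5 (OH in the target), C-6 (O to ring D).
- ArAB = 2,6-dimethoxy-4-(2,4,6-trimethoxyphenoxy)phenyl; ArDEF = 4-[3,5-dimethoxy-4-(3,4,5-trimethoxyphenoxy)phenoxy]-3,5-dimethoxyphenyl.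
- Assumption: compounds 1, 2, 6, 10, 11 and 18 are taken as purchased; 22, 23, 25 and 27 are racemic.

**Route**

Step 1
Reactants: 1 2,4,6-trimethoxyphenol; 2 4-bromo-2,6-dimethoxybenzaldehyde
Product: 3 2,6-dimethoxy-4-(2,4,6-trimethoxyphenoxy)benzaldehyde
Conditions: CuI (10 mol %), picolinic acid (20 mol %), K3PO4, DMSO, 90 °C, argon
Reagents that add atoms: none
Why: Ullmann diaryl ether coupling in which the bromide is unhindered and activated by the para formyl group, and the CuI/picolinic acid system is known to arylate 2,6-disubstituted phenols, so the hindered oxygen of 1 should be arylated under oxygen-free conditions.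

Step 2
Reactants: 3 2,6-dimethoxy-4-(2,4,6-trimethoxyphenoxy)benzaldehyde
Product: 5 2,6-dimethoxy-4-(2,4,6-trimethoxyphenoxy)phenol, via aryl formate 4 (not isolated)
Conditions: H2O2 (30 % aq.), H2SO4 (cat.), MeOH, 0 → 25 °C
Reagents that add atoms: hydrogen peroxide, OO
Why: Acid-catalysed Dakin oxidation, in which the electron-rich 2,6-dimethoxy-4-aryloxyphenyl group migrates readily in the peroxyhemiacetal and formate 4 is methanolysed in the same flask, while cold dilute peroxide should spare the electron-rich ring A.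

Step 3
Reactants: 5 2,6-dimethoxy-4-(2,4,6-trimethoxyphenoxy)phenol; 6 trichloroethylene
Product: 7 2-{[(E)-1,2-dichloroethenyl]oxy}-1,3-dimethoxy-5-(2,4,6-trimethoxyphenoxy)benzene
Conditions: K2CO3, DMF, 70 °C
Reagents that add atoms: none
Why: Base-mediated anti addition of the phenoxide to dichloroacetylene generated in situ from trichloroethylene is the standard first stage of the dichlorovinyl ether route to ynol ethers and gives the (E)-ether.

Step 4
Reactants: 7 2-{[(E)-1,2-dichloroethenyl]oxy}-1,3-dimethoxy-5-(2,4,6-trimethoxyphenoxy)benzene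
Product: 9 2-ethynyloxy-1,3-dimethoxy-5-(2,4,6-trimethoxyphenoxy)benzene, via lithium acetylide 8 (not isolated)
Conditions: n-BuLi (2.3 equiv), Et2O, −78 → −40 °C; then H2O, −78 °C; filtered through basic alumina, kept cold in solution and used the same day
Reagents that add atoms: none
Why: Dehydrochlorination followed by lithium–chlorine exchange of a 1,2-dichlorovinyl ether with two equivalents of n-BuLi (Greene-type ynol ether synthesis) gives acetylide 8, and cold protonation releases the terminal ynol ether, which the two ortho methoxy groups shield against oligomerisation.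

Step 5
Reactants: 10 3,4,5-trimethoxyphenol; 11 4-bromo-3,5-dimethoxybenzaldehyde
Product: 12 3,5-dimethoxy-4-(3,4,5-trimethoxyphenoxy)benzaldehyde
Conditions: CuI (20 mol %), picolinic acid (40 mol %), K3PO4, DMSO, 100 °C, argon
Reagents that add atoms: none
Why: Ullmann diaryl ether coupling on a bromide flanked by two methoxy groups, where the para formyl group activates the C–Br bond, phenol 10 is unhindered and the picolinic acid ligand was developed for ortho-substituted partners, so the crowded F–O–E ether should form.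

Step 6
Reactants: 12 3,5-dimethoxy-4-(3,4,5-trimethoxyphenoxy)benzaldehyde
Product: 14 3,5-dimethoxy-4-(3,4,5-trimethoxyphenoxy)phenol, via aryl formate 13 (not isolated)
Conditions: H2O2 (30 % aq.), H2SO4 (cat.), MeOH, 0 → 25 °C
Reagents that add atoms: hydrogen peroxide, OO
Why: Acid-catalysed Dakin oxidation, the para aryloxy and two meta methoxy groups giving the aryl group enough migratory aptitude (as in the conversion of 3,4,5-trimethoxybenzaldehyde into its phenol), with methanolysis of formate 13 in situ.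

Step 7
Reactants: 14 3,5-dimethoxy-4-(3,4,5-trimethoxyphenoxy)phenol; 11 4-bromo-3,5-dimethoxybenzaldehyde
Product: 15 4-[3,5-dimethoxy-4-(3,4,5-trimethoxyphenoxy)phenoxy]-3,5-dimethoxybenzaldehyde
Conditions: CuI (20 mol %), picolinic acid (40 mol %), K3PO4, DMSO, 100 °C, argon
Reagents that add atoms: none
Why: Second Ullmann diaryl ether coupling of the same type as step 5, with the unhindered phenolic oxygen of 14 attacking the formyl-activated, di-ortho-methoxy bromide to form the E–O–D ether.

Step 8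
Reactants: 15 4-[3,5-dimethoxy-4-(3,4,5-trimethoxyphenoxy)phenoxy]-3,5-dimethoxybenzaldehyde
Product: 17 4-[3,5-dimethoxy-4-(3,4,5-trimethoxyphenoxy)phenoxy]-3,5-dimethoxyphenol, via aryl formate 16 (not isolated)
Conditions: H2O2 (30 % aq.), H2SO4 (cat.), MeOH, 0 → 25 °C
Reagents that add atoms: hydrogen peroxide, OO
Why: Acid-catalysed Dakin oxidation as in step 6, giving the D–E–F phenol (ArDEF–OH) whose hydroxyl sits on the unhindered carbon of ring D.

Step 9
Reactants: 18 squaric acid (3,4-dihydroxycyclobut-3-ene-1,2-dione)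
Product: 19 3,4-dichlorocyclobut-3-ene-1,2-dione
Conditions: (COCl)2 (2.2 equiv), DMF (cat.), 1,2-dichloroethane, 50 °C
Reagents that add atoms: oxalyl chloride, O=C(Cl)C(Cl)=O
Why: Vilsmeier-type chlorination of the two vinylogous acid hydroxyls is the standard preparation of squaric acid dichloride.

Step 10
Reactants: 19 3,4-dichlorocyclobut-3-ene-1,2-dione; 17 4-[3,5-dimethoxy-4-(3,4,5-trimethoxyphenoxy)phenoxy]-3,5-dimethoxyphenol
Product: 21 3-methoxy-4-(ArDEF-oxy)cyclobut-3-ene-1,2-dione, via chloro aryloxy squarate 20 (not isolated)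
Conditions: 19 (1.5 equiv), i-Pr2NEt, CH2Cl2, −78 → −20 °C, slow addition of 17; then MeOH, i-Pr2NEt, −20 → 0 °C
Reagents that add atoms: methanol, CO
Why: Sequential addition–elimination at the two vinylogous acid chloride carbons, in which the first aryloxy group deactivates the remaining chloride so that mono-substitution prevails with excess 19 and methanol then takes the second chloride, avoiding the thermodynamically unfavourable exchange of methoxide for aryloxide on dimethyl squarate.

Step 11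
Reactants: 21 3-methoxy-4-(ArDEF-oxy)cyclobut-3-ene-1,2-dione
Product: 22 racemic 4-hydroxy-3-methoxy-2-(ArDEF-oxy)cyclobut-2-en-1-one
Conditions: LiAlH(OtBu)3 (1.1 equiv), THF, −78 °C; then H2O (pH 7 buffer)
Reagents that add atoms: none
Why: Mono-reduction of a squarate ester carbonyl with LiAlH(OtBu)3 is the standard entry to 4-hydroxycyclobutenones, and here the carbonyl beside the methoxy-bearing carbon is conjugated only with the weakly donating aryloxy group and has the smaller neighbour, so hydride should add there and leave the ketone beside the aryloxy carbon, the new stereocentre forming as a racemate that step 13 erases.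

Step 12
Reactants: 22 racemic 4-hydroxy-3-methoxy-2-(ArDEF-oxy)cyclobut-2-en-1-one
Product: 23 racemic 3,4-dimethoxy-2-(ArDEF-oxy)cyclobut-2-en-1-one
Conditions: MeI (10 equiv), Ag2O (3 equiv), MeCN, 25 °C, dark
Reagents that add atoms: iodomethane, CI
Why: Purdie-type O-methylation with MeI/Ag2O is the established near-neutral way to cap 4-hydroxycyclobutenones, avoiding acid-induced loss of methanol and removing the free hydroxyl that would otherwise trap the ketene as a butenolide on heating.

Step 13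
Reactants: 23 racemic 3,4-dimethoxy-2-(ArDEF-oxy)cyclobut-2-en-1-one; 9 2-ethynyloxy-1,3-dimethoxy-5-(2,4,6-trimethoxyphenoxy)benzene
Product: 28 5-[2,6-dimethoxy-4-(2,4,6-trimethoxyphenoxy)phenoxy]-4-{4-[3,5-dimethoxy-4-(3,4,5-trimethoxyphenoxy)phenoxy]-3,5-dimethoxyphenoxy}-2,3-dimethoxyphenol, via vinylketene 24 (not isolated), via vinylcyclobutenone 25 (not isolated), via dienylketene 26 (not isolated), via cyclohexadienone 27 (not isolated)
Conditions: 9 (1.5 equiv), PhMe (0.3 M), 90 → 110 °C, sealed tube, argon; then K2CO3, MeOH, 25 °C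
Reagents that add atoms: none
Why: Heating opens 23 by conrotatory 4π electrocyclic ring opening, the C-4 methoxy group rotating outward, to vinylketene 24, whose ketene carbon is attacked by the nucleophilic terminal CH of ynol ether 9 in a regiospecific [2+2] cycloaddition that gives 4-vinylcyclobutenone 25 (bonds C-2–C-3 and C-1–C-6). A second 4π opening of 25, with the aryloxy group turning outward and the vinyl group inward, gives the (Z)-dienylketene 26, which closes ring C by thermal disrotatory 6π electrocyclisation between the ketene carbon and the methoxy-bearing vinyl terminus (bond C-3–C-4) to cyclohexadienone 27, and enolisation gives phenol 28. The closest known reaction type is the Danheiser benzannulation of cyclobutenones with alkoxy- and siloxyalkynes, which gives 3-alkoxyphenols with this regiochemistry, and squarate-derived cyclobutenones are known to open to ketenes in the same temperature range. The stereocentres of 23, 25 and 27 are transient and are lost on aromatisation, so no stereocontrol is needed. The step needs regioselectivity in the [2+2] event, which the polarised O–C≡C–H unit secures (C-2–H ends up between the new phenol and the ring B ether, and the two aryl ethers end up adjacent), and it needs the ketene to be trapped by the alkyne and not by product phenol, which the excess of 9 at high concentration favours, while the closing carbonate methanolysis returns any aryl ester of 28 to the phenol.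

Step 14
Reactants: 28 5-[2,6-dimethoxy-4-(2,4,6-trimethoxyphenoxy)phenoxy]-4-{4-[3,5-dimethoxy-4-(3,4,5-trimethoxyphenoxy)phenoxy]-3,5-dimethoxyphenoxy}-2,3-dimethoxyphenol
Product: 29 4-{4-[3,5-dihydroxy-4-(3,4,5-trihydroxyphenoxy)phenoxy]-3,5-dihydroxyphenoxy}-5-[2,6-dihydroxy-4-(2,4,6-trihydroxyphenoxy)phenoxy]benzene-1,2,3-triol (CNP0270681.0)
Conditions: BBr3 (30 equiv), CH2Cl2, −78 → 25 °C, argon; then H2O, 0 °C; degassed work-up, reverse-phase chromatography
Reagents that add atoms: none
Why: Lewis acid-mediated aryl methyl ether cleavage with BBr3 (bromide attacks the methyl carbon of the boron-complexed ether) removes all fourteen methyl groups, while the diaryl ether bonds, which offer no sp3 carbon for attack, should stay intact.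

**Compound list**
1 | 2,4,6-trimethoxyphenol | COc1cc(OC)c(O)c(OC)c1 | starting material
2 | 4-bromo-2,6-dimethoxybenzaldehyde | COc1cc(Br)cc(OC)c1C=O | starting material
3 | 2,6-dimethoxy-4-(2,4,6-trimethoxyphenoxy)benzaldehyde | COc1cc(Oc2c(OC)cc(OC)cc2OC)cc(OC)c1C=O | intermediate
4 | 2,6-dimethoxy-4-(2,4,6-trimethoxyphenoxy)phenyl formate (formed in the flask) | COc1cc(Oc2c(OC)cc(OC)cc2OC)cc(OC)c1OC=O | intermediate
5 | 2,6-dimethoxy-4-(2,4,6-trimethoxyphenoxy)phenol (A–B phenol, ArAB–OH) | COc1cc(Oc2c(OC)cc(OC)cc2OC)cc(OC)c1O | intermediate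
6 | trichloroethylene | ClC=C(Cl)Cl | starting material
7 | 2-{[(E)-1,2-dichloroethenyl]oxy}-1,3-dimethoxy-5-(2,4,6-trimethoxyphenoxy)benzene | Cl/C=C(/Cl)Oc1c(OC)cc(Oc2c(OC)cc(OC)cc2OC)cc1OC | intermediate
8 | {[2,6-dimethoxy-4-(2,4,6-trimethoxyphenoxy)phenoxy]ethynyl}lithium (formed in the flask) | [Li]C#COc1c(OC)cc(Oc2c(OC)cc(OC)cc2OC)cc1OC | intermediate
9 | 2-ethynyloxy-1,3-dimethoxy-5-(2,4,6-trimethoxyphenoxy)benzene (A–B aryl ethynyl ether) | C#COc1c(OC)cc(Oc2c(OC)cc(OC)cc2OC)cc1OC | intermediate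
10 | 3,4,5-trimethoxyphenol | COc1cc(O)cc(OC)c1OC | starting material
11 | 4-bromo-3,5-dimethoxybenzaldehyde | COc1cc(C=O)cc(OC)c1Br | starting material
12 | 3,5-dimethoxy-4-(3,4,5-trimethoxyphenoxy)benzaldehyde | COc1cc(C=O)cc(OC)c1Oc1cc(OC)c(OC)c(OC)c1 | intermediate
13 | 3,5-dimethoxy-4-(3,4,5-trimethoxyphenoxy)phenyl formate (formed in the flask) | COc1cc(OC=O)cc(OC)c1Oc1cc(OC)c(OC)c(OC)c1 | intermediate
14 | 3,5-dimethoxy-4-(3,4,5-trimethoxyphenoxy)phenol | COc1cc(O)cc(OC)c1Oc1cc(OC)c(OC)c(OC)c1 | intermediate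
15 | 4-[3,5-dimethoxy-4-(3,4,5-trimethoxyphenoxy)phenoxy]-3,5-dimethoxybenzaldehyde | COc1cc(C=O)cc(OC)c1Oc1cc(OC)c(Oc2cc(OC)c(OC)c(OC)c2)c(OC)c1 | intermediate
16 | 4-[3,5-dimethoxy-4-(3,4,5-trimethoxyphenoxy)phenoxy]-3,5-dimethoxyphenyl formate (formed in the flask) | COc1cc(OC=O)cc(OC)c1Oc1cc(OC)c(Oc2cc(OC)c(OC)c(OC)c2)c(OC)c1 | intermediate
17 | 4-[3,5-dimethoxy-4-(3,4,5-trimethoxyphenoxy)phenoxy]-3,5-dimethoxyphenol (D–E–F phenol, ArDEF–OH) | COc1cc(O)cc(OC)c1Oc1cc(OC)c(Oc2cc(OC)c(OC)c(OC)c2)c(OC)c1 | intermediate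
18 | squaric acid (3,4-dihydroxycyclobut-3-ene-1,2-dione) | OC1=C(O)C(=O)C1=O | starting material
19 | 3,4-dichlorocyclobut-3-ene-1,2-dione | ClC1=C(Cl)C(=O)C1=O | intermediate
20 | 3-chloro-4-(ArDEF-oxy)cyclobut-3-ene-1,2-dione (formed in the flask) | ClC1=C(Oc2cc(OC)c(Oc3cc(OC)c(Oc4cc(OC)c(OC)c(OC)c4)c(OC)c3)c(OC)c2)C(=O)C1=O | intermediate
21 | 3-methoxy-4-(ArDEF-oxy)cyclobut-3-ene-1,2-dione | COC1=C(Oc2cc(OC)c(Oc3cc(OC)c(Oc4cc(OC)c(OC)c(OC)c4)c(OC)c3)c(OC)c2)C(=O)C1=O | intermediate
22 | racemic 4-hydroxy-3-methoxy-2-(ArDEF-oxy)cyclobut-2-en-1-one | OC1C(OC)=C(Oc2cc(OC)c(Oc3cc(OC)c(Oc4cc(OC)c(OC)c(OC)c4)c(OC)c3)c(OC)c2)C1=O | intermediate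
23 | racemic 3,4-dimethoxy-2-(ArDEF-oxy)cyclobut-2-en-1-one | COC1C(OC)=C(Oc2cc(OC)c(Oc3cc(OC)c(Oc4cc(OC)c(OC)c(OC)c4)c(OC)c3)c(OC)c2)C1=O | intermediate
24 | (3Z)-2-(ArDEF-oxy)-3,4-dimethoxybuta-1,3-dien-1-one (vinylketene, formed in the flask) | CO/C=C(OC)/C(Oc1cc(OC)c(Oc2cc(OC)c(Oc3cc(OC)c(OC)c(OC)c3)c(OC)c2)c(OC)c1)=C=O | intermediate
25 | racemic 3-(ArAB-oxy)-4-(ArDEF-oxy)-4-[(Z)-1,2-dimethoxyethenyl]cyclobut-2-en-1-one (formed in the flask) | O=C1C=C(Oc2c(OC)cc(Oc3c(OC)cc(OC)cc3OC)cc2OC)C1(Oc1cc(OC)c(Oc2cc(OC)c(Oc3cc(OC)c(OC)c(OC)c3)c(OC)c2)c(OC)c1)/C(OC)=C/OC | intermediate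
26 | (3Z,5Z)-3-(ArAB-oxy)-4-(ArDEF-oxy)-5,6-dimethoxyhexa-1,3,5-trien-1-one (dienylketene, formed in the flask) | O=C=C/C(Oc1c(OC)cc(Oc2c(OC)cc(OC)cc2OC)cc1OC)=C(Oc1cc(OC)c(Oc2cc(OC)c(Oc3cc(OC)c(OC)c(OC)c3)c(OC)c2)c(OC)c1)\C(OC)=C\OC | intermediate
27 | racemic 3-(ArAB-oxy)-4-(ArDEF-oxy)-5,6-dimethoxycyclohexa-2,4-dien-1-one (formed in the flask) | O=C1C=C(Oc2c(OC)cc(Oc3c(OC)cc(OC)cc3OC)cc2OC)C(Oc2cc(OC)c(Oc3cc(OC)c(Oc4cc(OC)c(OC)c(OC)c4)c(OC)c3)c(OC)c2)=C(OC)C1OC | intermediate
28 | 5-(ArAB-oxy)-4-(ArDEF-oxy)-2,3-dimethoxyphenol (hexamer with free C-3 hydroxyl and fourteen methyl ethers) | Oc1cc(Oc2c(OC)cc(Oc3c(OC)cc(OC)cc3OC)cc2OC)c(Oc2cc(OC)c(Oc3cc(OC)c(Oc4cc(OC)c(OC)c(OC)c4)c(OC)c3)c(OC)c2)c(OC)c1OC | intermediate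
29 | 4-{4-[3,5-dihydroxy-4-(3,4,5-trihydroxyphenoxy)phenoxy]-3,5-dihydroxyphenoxy}-5-[2,6-dihydroxy-4-(2,4,6-trihydroxyphenoxy)phenoxy]benzene-1,2,3-triol (CNP0270681.0) | Oc1cc(O)c(Oc2cc(O)c(Oc3cc(O)c(O)c(O)c3Oc3cc(O)c(Oc4cc(O)c(Oc5cc(O)c(O)c(O)c5)c(O)c4)c(O)c3)c(O)c2)c(O)c1 | target

**Totals**
Total step count: 14. Longest linear sequence: 9 steps (steps 5, 6, 7, 8, 10, 11, 12, 13, 14).

**Steps most likely to fail**

1. Step 13. Re-closure of vinylketene 24 to 23 may outrun the [2+2] addition, the terminal ynol ether 9 may oligomerise at the temperature needed for ring opening, or the ketene may be consumed by product phenol, so that ring C is not formed. The fallback builds the two ring C ethers by catalysed couplings on a preformed ring C; it sets out from phenols 5 and 17 and comes back to the route at target 29.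
 - Rieche formylation of commercial 5-bromo-1,2,3-trimethoxybenzene (Cl2CHOMe, TiCl4, CH2Cl2, 0 °C) should give 6-bromo-2,3,4-trimethoxybenzaldehyde F1, whose bromide is activated by the ortho formyl group.
 - Ullmann coupling of 5 with F1 under the conditions of step 1 would give 6-(ArAB-oxy)-2,3,4-trimethoxybenzaldehyde F2, which holds the C-1 ether.
 - Dakin oxidation as in step 2 would pass through the aryl formate F3 to 6-(ArAB-oxy)-2,3,4-trimethoxyphenol F4, which carries the free C-6 hydroxyl.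
 - Phenol 17 would be converted with Tf2O and pyridine into the aryl triflate F5.
 - Palladium-catalysed C–O coupling of the hindered phenol F4 with the unhindered triflate F5 (Pd(OAc)2, 2-di-tert-butylphosphino-2',4',6'-triisopropylbiphenyl, K3PO4, toluene, 100 °C) would give the pentadecamethyl ether F6, which differs from 28 only by a methyl ether at C-3.
 - BBr3 as in step 14 would then give 29.

2. Step 11. Hydride delivery may fail to discriminate between the two carbonyl groups, or may add in conjugate fashion and expel aryloxide, giving the regioisomeric hydroxycyclobutenone with the aryloxy group β to the ketone. The fallback removes the need for discrimination; it sets out from 19 and 17 and comes back at 23.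
 - Two equivalents of 17 with 19 (i-Pr2NEt, CH2Cl2, −78 → 0 °C) would give, through 20, the symmetrical 3,4-bis(ArDEF-oxy)cyclobut-3-ene-1,2-dione F7, whose carbonyls are equivalent.
 - LiAlH(OtBu)3 as in step 11 would give racemic 4-hydroxy-2,3-bis(ArDEF-oxy)cyclobut-2-en-1-one F8.
 - MeI/Ag2O as in step 12 would give racemic 4-methoxy-2,3-bis(ArDEF-oxy)cyclobut-2-en-1-one F9.
 - One equivalent of NaOMe in MeOH/THF at −20 °C would exchange only the β-aryloxy group by vinylogous ester addition–elimination, a path closed to the α-aryloxy group, giving 23 and returning one equivalent of 17 for reuse.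

3. Step 14. Ether cleavage may stall before all fourteen methyl groups are removed, and the free pentadecaphenol may oxidise in air or bind irreversibly to the stationary phase during isolation. The fallback isolates the product through a stable derivative; it sets out from 28 and comes back at 29.
 - After the BBr3 treatment and a methanol quench, the crude polyphenol would be acetylated (Ac2O, pyridine, DMAP) to the pentadecaacetate F10.
 - F10 should be air-stable and can be chromatographed on silica, so that partly methylated material is separated and resubjected.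
 - Acid-catalysed methanolysis under oxygen-free conditions (HCl in degassed MeOH, generated from AcCl, 25–40 °C) would then release 29 without exposing phenolates to air.

**Further compounds**
F1 | step 13 | 6-bromo-2,3,4-trimethoxybenzaldehyde | COc1cc(Br)c(C=O)c(OC)c1OC
F2 | step 13 | 6-[2,6-dimethoxy-4-(2,4,6-trimethoxyphenoxy)phenoxy]-2,3,4-trimethoxybenzaldehyde | COc1cc(Oc2c(OC)cc(Oc3c(OC)cc(OC)cc3OC)cc2OC)c(C=O)c(OC)c1OC
F3 | step 13 | 6-[2,6-dimethoxy-4-(2,4,6-trimethoxyphenoxy)phenoxy]-2,3,4-trimethoxyphenyl formate | COc1cc(Oc2c(OC)cc(Oc3c(OC)cc(OC)cc3OC)cc2OC)c(OC=O)c(OC)c1OC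
F4 | step 13 | 6-[2,6-dimethoxy-4-(2,4,6-trimethoxyphenoxy)phenoxy]-2,3,4-trimethoxyphenol | COc1cc(Oc2c(OC)cc(Oc3c(OC)cc(OC)cc3OC)cc2OC)c(O)c(OC)c1OC
F5 | step 13 | 4-[3,5-dimethoxy-4-(3,4,5-trimethoxyphenoxy)phenoxy]-3,5-dimethoxyphenyl trifluoromethanesulfonate | COc1cc(OS(=O)(=O)C(F)(F)F)cc(OC)c1Oc1cc(OC)c(Oc2cc(OC)c(OC)c(OC)c2)c(OC)c1
F6 | step 13 | pentadecamethyl ether of 29 (28 with a methyl ether at C-3) | COc1cc(Oc2c(OC)cc(Oc3c(OC)cc(OC)cc3OC)cc2OC)c(Oc2cc(OC)c(Oc3cc(OC)c(Oc4cc(OC)c(OC)c(OC)c4)c(OC)c3)c(OC)c2)c(OC)c1OC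
F7 | step 11 | 3,4-bis(ArDEF-oxy)cyclobut-3-ene-1,2-dione | O=C1C(=O)C(Oc2cc(OC)c(Oc3cc(OC)c(Oc4cc(OC)c(OC)c(OC)c4)c(OC)c3)c(OC)c2)=C1Oc1cc(OC)c(Oc2cc(OC)c(Oc3cc(OC)c(OC)c(OC)c3)c(OC)c2)c(OC)c1
F8 | step 11 | racemic 4-hydroxy-2,3-bis(ArDEF-oxy)cyclobut-2-en-1-one | OC1C(Oc2cc(OC)c(Oc3cc(OC)c(Oc4cc(OC)c(OC)c(OC)c4)c(OC)c3)c(OC)c2)=C(Oc2cc(OC)c(Oc3cc(OC)c(Oc4cc(OC)c(OC)c(OC)c4)c(OC)c3)c(OC)c2)C1=O
F9 | step 11 | racemic 4-methoxy-2,3-bis(ArDEF-oxy)cyclobut-2-en-1-one | COC1C(Oc2cc(OC)c(Oc3cc(OC)c(Oc4cc(OC)c(OC)c(OC)c4)c(OC)c3)c(OC)c2)=C(Oc2cc(OC)c(Oc3cc(OC)c(Oc4cc(OC)c(OC)c(OC)c4)c(OC)c3)c(OC)c2)C1=O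
F10 | step 14 | pentadecaacetate of 29 | CC(=O)Oc1cc(OC(C)=O)c(Oc2cc(OC(C)=O)c(Oc3cc(OC(C)=O)c(OC(C)=O)c(OC(C)=O)c3Oc3cc(OC(C)=O)c(Oc4cc(OC(C)=O)c(Oc5cc(OC(C)=O)c(OC(C)=O)c(OC(C)=O)c5)c(OC(C)=O)c4)c(OC(C)=O)c3)c(OC(C)=O)c2)c(OC(C)=O)c1
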